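**Retrosynthetic overview**
1. Lactone ring last: target 27 ⇐ macrocyclic γ-hydroxy acrylate 26 (from bis-silyl ether 25) by desilylation and lactonisation.
2. Ten-membered ring first: 25 ⇐ keto aldehyde 24 by intramolecular carbene-catalysed acyl-anion (Breslow) addition of the C1 aldehyde to the C10 methyl ketone (C1–C10 bond, sets C10).
3. 24 ⇐ Z-vinyl iodide 18 + 3,3-diethoxypropanal 20 (C3–C4, Nozaki–Hiyama–Kishi coupling, sets C3).
4. 18 ⇐ aldehyde 12 + hydroxyacetone 13 (C8–C9, L-proline aldol, sets C8 and C9), then acetate and angelate.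
5. 12 ⇐ itaconate-derived N-acylthiazolidinethione 8 + (Z)-3-iodobut-2-enal 4 (C6–C7, Crimmins syn-aldol, sets C6 and C7).

Assumption: carbon locants C1–C15 in the text follow germacrane numbering of the target (C1 ketone, C3 carbinol, C4=C5 alkene, C6 lactone carbinol, C7, C8 angelate carbon, C9 acetate carbon, C10 tertiary carbinol, C11=C13 methylene, C12 ester/lactone carbonyl).

**Step 1**
Reactants: 1 but-2-yn-1-ol
Product: 3 (2Z)-3-iodobut-2-en-1-ol, via cyclic alkenylalanate 2 (not isolated)
Conditions: NaAlH2(OCH2CH2OCH3)2, THF, 0 °C to rt; then I2, −78 °C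
Reagents that add atoms: iodine, II
Why: Hydroxyl-directed trans-hydroalumination of the propargylic alcohol and iodinolysis with retention place iodine cis to CH2OH, which fixes the later C4=C5 Z geometry (directed hydroalumination–iodination).

**Step 2**
Reactants: 3 (2Z)-3-iodobut-2-en-1-ol
Product: 4 (2Z)-3-iodobut-2-enal
Conditions: MnO2, CH2Cl2, rt
Reagents that add atoms: none
Why: Allylic alcohol oxidation with manganese dioxide is neutral and does not scramble the Z-iodoalkene.

**Step 3**
Reactants: 5 itaconic anhydride; 6 (4S)-4-benzyl-1,3-thiazolidine-2-thione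
Product: 8 itaconate N-acylthiazolidinethione methyl ester, via N-acylthiazolidinethione acid 7 (not isolated)
Conditions: 6, NaH, THF, 0 °C; 5, −78 to 0 °C; AcOH; then MeOH, Me3SiCHN2, 0 °C
Reagents that add atoms: (trimethylsilyl)diazomethane, C[Si](C)(C)C=[N+]=[N-]
Why: The thiazolidinethione anion opens the anhydride at the unconjugated, less hindered carbonyl (regioselective N-acylation by anhydride opening) and the freed acrylic acid is esterified by the diazoalkane.

**Step 4**
Reactants: 8 itaconate N-acylthiazolidinethione methyl ester; 4 (2Z)-3-iodobut-2-enal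
Product: 10 syn-aldol adduct (free C6 hydroxyl), via trichlorotitanium Z-enolate 9 (not isolated)
Conditions: TiCl4, i-Pr2NEt, N-methyl-2-pyrrolidinone, CH2Cl2, 0 °C; then 4, −78 to 0 °C
Reagents that add atoms: none
Why: Crimmins titanium-enolate aldol in the "Evans syn" mode: the Z-enolate of the (S)-auxiliary adds through a Zimmerman–Traxler chair on the face away from the benzyl group, giving the syn adduct with C6 and C7 as in the target (syn here corresponds to the trans lactone).

**Step 5**
Reactants: 10 syn-aldol adduct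
Product: 11 C6 triethylsilyl ether
Conditions: Et3SiOTf, 2,6-lutidine, CH2Cl2, −78 °C
Reagents that add atoms: triethylsilyl trifluoromethanesulfonate, CC[Si](CC)(CC)OS(=O)(=O)C(F)(F)F
Why: Silyl ether formation blocks retro-aldol and premature lactonisation, so the acrylate stays a poorly electrophilic 2-substituted ester through the amine- and carbene-catalysed steps.

**Step 6**
Reactants: 11 C6 triethylsilyl ether
Product: 12 C8 aldehyde
Conditions: i-Bu2AlH (1.2 equiv), CH2Cl2, −78 °C
Reagents that add atoms: none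
Why: Reductive cleavage of the activated N-acylthiazolidinethione stops at the aldehyde because the tetrahedral aluminate is stable at −78 °C, while the conjugated methyl ester and the vinyl iodide are untouched; the aldehyde is used at once to avoid epimerisation at C7.

**Step 7**
Reactants: 12 C8 aldehyde; 13 hydroxyacetone
Product: 14 anti-8,9-diol methyl ketone
Conditions: L-proline (30 mol %), 13 (20 equiv), DMSO, rt
Reagents that add atoms: none
Why: List–Notz proline-catalysed direct aldol (enamine catalysis): the enamine formed at the hydroxylated carbon attacks the re face of the α-branched aldehyde in the acid-organised chair, giving the anti diol 8S,9S under catalyst control and bringing in the C10 methyl ketone.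

**Step 8**
Reactants: 14 anti-8,9-diol methyl ketone
Product: 15 C9 monoacetate
Conditions: Ac2O (1.1 equiv), pyridine, CH2Cl2, −20 °C
Reagents that add atoms: acetic anhydride, CC(=O)OC(C)=O
Why: Site-selective esterification: the C9 hydroxyl next to the ketone is more acidic and far less hindered than the C8 hydroxyl flanked by the branched C7, so one equivalent of anhydride acetylates C9 only.

**Step 9**
Reactants: 15 C9 monoacetate; 16 angelic acid
Product: 18 C8 angelate C9 acetate vinyl iodide, via angelic 2,4,6-trichlorobenzoic anhydride 17 (not isolated)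
Conditions: 16, 2,4,6-trichlorobenzoyl chloride, Et3N, toluene, rt; then 15, 80 °C
Reagents that add atoms: none
Why: Yamaguchi-type mixed-anhydride esterification without a nucleophilic catalyst acylates the hindered C8 alcohol and transfers the (Z)-2-methylbut-2-enoyl group without isomerisation to tiglate.

**Step 10**
Reactants: 19 3,3-diethoxypropan-1-ol
Product: 20 3,3-diethoxypropanal
Conditions: Dess–Martin periodinane, pyridine, CH2Cl2, 0 °C to rt
Reagents that add atoms: none
Why: Buffered Dess–Martin oxidation gives the aldehyde without touching the acid-sensitive acetal.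

**Step 11**
Reactants: 18 C8 angelate C9 acetate vinyl iodide; 20 3,3-diethoxypropanal
Product: 21 C3 allylic alcohol diethyl acetal
Conditions: CrCl2 (4 equiv), (R)-N-[2-(4-isopropyl-4,5-dihydro-1,3-oxazol-2-yl)-6-methylphenyl]methanesulfonamide, Et3N, NiCl2 (2 mol %), THF, rt
Reagents that add atoms: none
Why: Nozaki–Hiyama–Kishi coupling: nickel-catalysed formation of the alkenylchromium with retention of the Z geometry and aldehyde-selective addition in the presence of ketone and esters; the chiral sulfonamide on chromium controls the C3 carbinol (3S; the ligand antipode is used if it proves to be the matched one).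

**Step 12**
Reactants: 21 C3 allylic alcohol diethyl acetal
Product: 24 C1 aldehyde bis(triethylsilyl) ether, via C3 triethylsilyl ether diethyl acetal 22 (not isolated), via N-(1-ethoxyalkyl)collidinium triflate 23 (not isolated)
Conditions: Et3SiOTf, 2,4,6-collidine, CH2Cl2, 0 °C; then H2O
Reagents that add atoms: triethylsilyl trifluoromethanesulfonate, CC[Si](CC)(CC)OS(=O)(=O)C(F)(F)F; water, O
Why: Fujioka acetal cleavage: the silyl triflate silylates the C3 hydroxyl and converts the acetal into a collidinium salt that water hydrolyses to the aldehyde, with no Brønsted acid, so silyl ethers, esters and the α-acetoxy ketone survive.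

**Step 13**
Reactants: 24 C1 aldehyde bis(triethylsilyl) ether
Product: 25 ten-membered α-ketol (bis-silyl ether, methyl acrylate)
Conditions: 2-(pentafluorophenyl)-6,7-dihydro-5H-pyrrolo[2,1-c][1,2,4]triazol-2-ium tetrafluoroborate (20 mol %), i-Pr2NEt (20 mol %), toluene (0.002 M), 45 °C, slow addition
Reagents that add atoms: none
Why: Proposed new method: the triazolylidene adds to the C1 aldehyde to give a Breslow acyl-anion equivalent that attacks the C10 ketone intramolecularly, closing the ten-membered ring and forming the tertiary α-ketol in one step; attack anti to the C9–OAc bond (polar Felkin–Anh) gives the 9,10-anti, 10S product, the Z-alkene and the run of substituted carbons pre-organise the chain, high dilution suppresses aldehyde homo-coupling and the 2-substituted acrylate is a poor Stetter acceptor; the closest known reaction type is the intramolecular aldehyde–ketone crossed benzoin reaction that forms five- and six-membered α-ketols.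

**Step 14**
Reactants: 25 ten-membered α-ketol
Product: 27 CNP0308559.2, via macrocyclic dihydroxy acrylate 26 (not isolated)
Conditions: HF·pyridine, THF, 0 °C to rt; then TsOH·H2O (cat.), CH2Cl2, rt
Reagents that add atoms: none
Why: Fluoride desilylation frees the C3 and C6 hydroxyls and acid-catalysed lactonisation of the γ-hydroxy acrylate closes the trans-fused α-methylene-γ-butyrolactone without touching any stereocentre.

**Compound list**
1 | but-2-yn-1-ol | CC#CCO | starting material
2 | sodium 2,2-bis(2-methoxyethoxy)-3-methyl-2,5-dihydro-1,2-oxaaluminol-2-uide (cyclic Z-alkenylalanate) | CC1=CCO[Al-]1(OCCOC)OCCOC.[Na+] | intermediate (not isolated)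
3 | (2Z)-3-iodobut-2-en-1-ol | C/C(I)=C/CO | intermediate
4 | (2Z)-3-iodobut-2-enal | C/C(I)=C/C=O | intermediate
5 | itaconic anhydride (3-methylideneoxolane-2,5-dione) | C=C1CC(=O)OC1=O | starting material
6 | (4S)-4-benzyl-1,3-thiazolidine-2-thione | S=C1N[C@@H](Cc2ccccc2)CS1 | starting material
7 | 4-[(4S)-4-benzyl-2-thioxo-1,3-thiazolidin-3-yl]-2-methylidene-4-oxobutanoic acid | C=C(C(=O)O)CC(=O)N1[C@@H](Cc2ccccc2)CSC1=S | intermediate (not isolated)
8 | methyl 4-[(4S)-4-benzyl-2-thioxo-1,3-thiazolidin-3-yl]-2-methylidene-4-oxobutanoate | C=C(C(=O)OC)CC(=O)N1[C@@H](Cc2ccccc2)CSC1=S | intermediate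
9 | trichlorotitanium (Z)-enolate of 8 | C=C(C(=O)OC)/C=C(\O[Ti](Cl)(Cl)Cl)N1[C@@H](Cc2ccccc2)CSC1=S | intermediate (not isolated)
10 | methyl (3S,4S,5Z)-3-{[(4S)-4-benzyl-2-thioxo-1,3-thiazolidin-3-yl]carbonyl}-4-hydroxy-6-iodo-2-methylidenehept-5-enoate | C=C(C(=O)OC)[C@@H]([C@H](O)/C=C(/C)I)C(=O)N1[C@@H](Cc2ccccc2)CSC1=S | intermediate
11 | methyl (3S,4S,5Z)-3-{[(4S)-4-benzyl-2-thioxo-1,3-thiazolidin-3-yl]carbonyl}-6-iodo-2-methylidene-4-[(triethylsilyl)oxy]hept-5-enoate | C=C(C(=O)OC)[C@@H]([C@H](O[Si](CC)(CC)CC)/C=C(/C)I)C(=O)N1[C@@H](Cc2ccccc2)CSC1=S | intermediate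
12 | methyl (3S,4S,5Z)-3-formyl-6-iodo-2-methylidene-4-[(triethylsilyl)oxy]hept-5-enoate | C=C(C(=O)OC)[C@@H]([C@H](O[Si](CC)(CC)CC)/C=C(/C)I)C=O | intermediate
13 | hydroxyacetone (1-hydroxypropan-2-one) | CC(=O)CO | starting material
14 | methyl (3R,4S,5Z)-3-[(1S,2S)-1,2-dihydroxy-3-oxobutyl]-6-iodo-2-methylidene-4-[(triethylsilyl)oxy]hept-5-enoate | C=C(C(=O)OC)[C@@H]([C@H](O[Si](CC)(CC)CC)/C=C(/C)I)[C@H](O)[C@H](O)C(C)=O | intermediate
15 | methyl (3R,4S,5Z)-3-[(1S,2S)-2-(acetyloxy)-1-hydroxy-3-oxobutyl]-6-iodo-2-methylidene-4-[(triethylsilyl)oxy]hept-5-enoate | C=C(C(=O)OC)[C@@H]([C@H](O[Si](CC)(CC)CC)/C=C(/C)I)[C@H](O)[C@H](OC(C)=O)C(C)=O | intermediate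
16 | angelic acid, (2Z)-2-methylbut-2-enoic acid | C/C=C(/C)C(=O)O | starting material
17 | (2Z)-2-methylbut-2-enoic 2,4,6-trichlorobenzoic anhydride | C/C=C(/C)C(=O)OC(=O)c1c(Cl)cc(Cl)cc1Cl | intermediate (not isolated)
18 | methyl (3R,4S,5Z)-3-[(1S,2S)-2-(acetyloxy)-1-{[(2Z)-2-methylbut-2-enoyl]oxy}-3-oxobutyl]-6-iodo-2-methylidene-4-[(triethylsilyl)oxy]hept-5-enoate | C=C(C(=O)OC)[C@@H]([C@H](O[Si](CC)(CC)CC)/C=C(/C)I)[C@H](OC(=O)/C(C)=C\C)[C@H](OC(C)=O)C(C)=O | intermediate
19 | 3,3-diethoxypropan-1-ol | CCOC(CCO)OCC | starting material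
20 | 3,3-diethoxypropanal | CCOC(CC=O)OCC | intermediate
21 | methyl (3R,4R,5Z,7S)-3-[(1S,2S)-2-(acetyloxy)-1-{[(2Z)-2-methylbut-2-enoyl]oxy}-3-oxobutyl]-9,9-diethoxy-7-hydroxy-6-methyl-2-methylidene-4-[(triethylsilyl)oxy]non-5-enoate | C=C(C(=O)OC)[C@@H]([C@H](O[Si](CC)(CC)CC)/C=C(/C)[C@@H](O)CC(OCC)OCC)[C@H](OC(=O)/C(C)=C\C)[C@H](OC(C)=O)C(C)=O | intermediate
22 | methyl (3R,4R,5Z,7S)-3-[(1S,2S)-2-(acetyloxy)-1-{[(2Z)-2-methylbut-2-enoyl]oxy}-3-oxobutyl]-9,9-diethoxy-6-methyl-2-methylidene-4,7-bis[(triethylsilyl)oxy]non-5-enoate | C=C(C(=O)OC)[C@@H]([C@H](O[Si](CC)(CC)CC)/C=C(/C)[C@@H](O[Si](CC)(CC)CC)CC(OCC)OCC)[C@H](OC(=O)/C(C)=C\C)[C@H](OC(C)=O)C(C)=O | intermediate (not isolated)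
23 | N-(1-ethoxyalkyl)-2,4,6-trimethylpyridinium triflate derived from 22 (C1 carries OEt and the pyridinium nitrogen) | C=C(C(=O)OC)[C@@H]([C@H](O[Si](CC)(CC)CC)/C=C(/C)[C@@H](O[Si](CC)(CC)CC)CC(OCC)[n+]1c(C)cc(C)cc1C)[C@H](OC(=O)/C(C)=C\C)[C@H](OC(C)=O)C(C)=O.[O-]S(=O)(=O)C(F)(F)F | intermediate (not isolated)
24 | methyl (3R,4R,5Z,7S)-3-[(1S,2S)-2-(acetyloxy)-1-{[(2Z)-2-methylbut-2-enoyl]oxy}-3-oxobutyl]-6-methyl-2-methylidene-9-oxo-4,7-bis[(triethylsilyl)oxy]non-5-enoate | C=C(C(=O)OC)[C@@H]([C@H](O[Si](CC)(CC)CC)/C=C(/C)[C@@H](O[Si](CC)(CC)CC)CC=O)[C@H](OC(=O)/C(C)=C\C)[C@H](OC(C)=O)C(C)=O | intermediate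
25 | methyl 2-[(1R,2R,3Z,5S,8S,9S,10S)-9-(acetyloxy)-8-hydroxy-4,8-dimethyl-10-{[(2Z)-2-methylbut-2-enoyl]oxy}-7-oxo-2,5-bis[(triethylsilyl)oxy]cyclodec-3-en-1-yl]prop-2-enoate | C=C(C(=O)OC)[C@H]1[C@H](O[Si](CC)(CC)CC)/C=C(/C)[C@@H](O[Si](CC)(CC)CC)CC(=O)[C@@](C)(O)[C@@H](OC(C)=O)[C@H]1OC(=O)/C(C)=C\C | intermediate
26 | methyl 2-[(1S,2R,3Z,5S,8S,9S,10S)-9-(acetyloxy)-2,5,8-trihydroxy-4,8-dimethyl-10-{[(2Z)-2-methylbut-2-enoyl]oxy}-7-oxocyclodec-3-en-1-yl]prop-2-enoate | C=C(C(=O)OC)[C@H]1[C@H](O)/C=C(/C)[C@@H](O)CC(=O)[C@@](C)(O)[C@@H](OC(C)=O)[C@H]1OC(=O)/C(C)=C\C | intermediate (not isolated)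
27 | (3aS,4S,5S,6S,9S,10Z,11aR)-5-(acetyloxy)-6,9-dihydroxy-6,10-dimethyl-3-methylidene-2,7-dioxo-2,3,3a,4,5,6,7,8,9,11a-decahydrocyclodeca[b]furan-4-yl (2Z)-2-methylbut-2-enoate (CNP0308559.2) | C=C1C(=O)O[C@@H]2/C=C(/C)[C@@H](O)CC(=O)[C@@](C)(O)[C@@H](OC(C)=O)[C@@H](OC(=O)/C(C)=C\C)[C@@H]12 | target

**Totals**
Total step count: 14. Longest linear sequence: 12 steps (1, 2, 4, 5, 6, 7, 8, 9, 11, 12, 13, 14).

**Three steps most likely to fail**

Step 13 (ten-membered ring closure by carbene catalysis). The open chain may prefer oligomerisation, or the α-ketol may revert. The fallback reverses the order of ring formation so that the rigid trans-lactone templates the medium ring. It sets out from 21. HF·pyridine in THF, then pyridinium p-toluenesulfonate in CH2Cl2, removes the C6 silyl group and closes the α-methylene lactone to give lactone acetal alcohol F1. Et3SiOTf/2,4,6-collidine, then water, gives the C3-silylated lactone aldehyde F2. The triazolium/i-Pr2NEt conditions of step 13 then close C1–C10 on this constrained substrate to give the 3-O-triethylsilyl ether of the target F3, and HF·pyridine returns to the route at 27.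

Step 7 (proline aldol on a hindered, enolisable α-branched aldehyde). Aldehyde 12 may stall or isomerise under amine catalysis. The fallback is an amine-free α-acetoxyallylation and Wacker sequence that sets out from 12. Indium powder and 3-bromoprop-1-enyl acetate in THF give the anti 1-hydroxy-2-acetoxybut-3-enyl adduct F4 (Felkin addition expected; the acetate is already in place, so step 8 is not needed). Esterification as in step 9 gives the angelate F5. Ketone-selective Wacker oxidation of the terminal vinyl group with PdCl2[2-(4,5-dihydro-1,3-oxazol-2-yl)quinoline], AgSbF6 and aqueous tert-butyl hydroperoxide returns to the route at 18.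

Step 9 (angelate on the hindered C8 alcohol next to an α-acetoxy ketone). Failure modes are no acylation, tiglate formation, or acetyl migration and C9 epimerisation on heating with amine. The fallback builds the Z-enoate on the alcohol by olefination and sets out from 15. DCC/DMAP esterification with 2-(diphenoxyphosphoryl)propanoic acid gives the phosphonate ester F6. An Ando-type Z-selective Horner–Wadsworth–Emmons reaction with acetaldehyde (NaI, DBU, THF, −78 to 0 °C) returns to the route at 18.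

**Further compounds**
F1 | step 13 | trans-α-methylene lactone from 21 with free C3 hydroxyl and C1 diethyl acetal | C=C1C(=O)O[C@H](/C=C(/C)[C@@H](O)CC(OCC)OCC)[C@H]1[C@H](OC(=O)/C(C)=C\C)[C@H](OC(C)=O)C(C)=O
F2 | step 13 | lactone aldehyde with C3 triethylsilyl ether | C=C1C(=O)O[C@H](/C=C(/C)[C@@H](O[Si](CC)(CC)CC)CC=O)[C@H]1[C@H](OC(=O)/C(C)=C\C)[C@H](OC(C)=O)C(C)=O
F3 | step 13 | 3-O-triethylsilyl ether of 27 | C=C1C(=O)O[C@@H]2/C=C(/C)[C@@H](O[Si](CC)(CC)CC)CC(=O)[C@@](C)(O)[C@@H](OC(C)=O)[C@@H](OC(=O)/C(C)=C\C)[C@@H]12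
F4 | step 7 | C10-vinyl analogue of 15 (side chain CH(OH)–CH(OAc)–CH=CH2, same configuration at C8 and C9) | C=C(C(=O)OC)[C@@H]([C@H](O[Si](CC)(CC)CC)/C=C(/C)I)[C@H](O)[C@H](OC(C)=O)C=C
F5 | step 7 | C8 angelate of F4 | C=C(C(=O)OC)[C@@H]([C@H](O[Si](CC)(CC)CC)/C=C(/C)I)[C@H](OC(=O)/C(C)=C\C)[C@H](OC(C)=O)C=C
F6 | step 9 | C8 2-(diphenoxyphosphoryl)propanoate of 15 | C=C(C(=O)OC)[C@@H]([C@H](O[Si](CC)(CC)CC)/C=C(/C)I)[C@H](OC(=O)C(C)P(=O)(Oc1ccccc1)Oc1ccccc1)[C@H](OC(C)=O)C(C)=O
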